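The tetralin is disconnected at C1–C8a. C1 is a benzylic stereocentre attached to fusion carbon C8a, which sits ortho to the C8 oxygen, so an aryl anion generated at C8a can displace oxygen from a configurationally defined C1. In one operation, bromine–lithium exchange and 6-exo opening of an (R)-oxirane close ring B (C1–C4, C4a, C8a), form the C1–C8a bond and set C1 by inversion, leaving C20 as CH2OH. The precursor is an acyclic aryl bromide: the 2-bromo-3,4-bis(methoxymethoxy)phenyl group on C4, the silyl-protected side chain (C11–C16) and a two-carbon tether to the terminal epoxide; C4/C11 come from an Ireland–Claisen rearrangement, C15 from the chiral pool.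

Key step: step 15

Remarks on the chemistry (made before the steps):
- Numbering: C1 (methyl-bearing) and C4 (chain-bearing) are the benzylic carbons, joined by C2 and C3; C4a and C8a are the fusion carbons; C5–H, C6 carboxyl, C7/C8 oxygens; side chain C11 (CH), C12–C14 (CH2), C15 (CH), C16 (OCH2); C20 is the C1 methyl. Target configuration: 1R, 4S, 11S, 15R, with C1-methyl and C4-chain trans.
- Abbreviations: Ar = 2-bromo-3,4-bis(methoxymethoxy)phenyl; MOM = methoxymethyl; TBS = tert-butyldimethylsilyl; Ts = 4-methylbenzenesulfonyl.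
- Design choice for the cyclisation substrate: O7 and O8 are carried as MOM ethers from the first step. MOM survives the organolithium steps, directs the later lithiation to C6 and leaves under the same mild acid as the other end-game groups, so no Lewis-acid ether cleavage is needed near the caffeate. The carboxyl enters directly as a tert-butyl ester.
- Assumption: 2-bromo-3,4-dihydroxybenzaldehyde and (E)-N-methoxy-N-methylbut-2-enamide are taken as commercially available.

Step 1
Reactants: 1 2-bromo-3,4-dihydroxybenzaldehyde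
Product: 2 2-bromo-3,4-bis(methoxymethoxy)benzaldehyde
Conditions: MOMCl, i-Pr2NEt, CH2Cl2, 0 °C to rt
Reagents that add atoms: chloromethyl methyl ether, COCCl
Why: O-alkylation of both phenols (acetal formation) under amine base should be clean because the aldehyde and the aryl bromide are inert to these conditions.

Step 2
Reactants: 2 2-bromo-3,4-bis(methoxymethoxy)benzaldehyde
Product: 4 2-Ar-acetonitrile, via N-(2-aryl-1-tosylethenyl)formamide 3 (not isolated)
Conditions: TosMIC, t-BuOK, DME, −40 °C; then MeOH, reflux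
Reagents that add atoms: p-toluenesulfonylmethyl isocyanide (TosMIC), Cc1ccc(cc1)S(=O)(=O)C[N+]#[C-]
Why: The van Leusen reductive cyanation should homologate the aldehyde by one carbon, since methoxide deformylates the tosylvinyl formamide and sulfinate loss gives the nitrile without touching the C–Br bond or the MOM acetals.

Step 3
Reactants: 4 2-Ar-acetonitrile
Product: 5 2-Ar-acetic acid
Conditions: KOH, EtOH/H2O, reflux; then 1 M HCl to pH 3–4 at 0 °C
Reagents that add atoms: potassium hydroxide, [K+].[OH-]; water, O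
Why: Alkaline nitrile hydrolysis (via the amide) is compatible with aryl MOM ethers and the aryl bromide, and cold, brief acidification should spare the acetals.

Step 4
Reactants: 6 (S)-3-bromo-2-methylpropan-1-ol
Product: 7 (S)-(3-bromo-2-methylpropoxy)(tert-butyl)dimethylsilane
Conditions: TBSCl, imidazole, CH2Cl2, 0 °C to rt
Reagents that add atoms: tert-butyldimethylsilyl chloride, CC(C)(C)[Si](C)(C)Cl
Why: Silylation of the primary alcohol leaves the stereocentre (the future C15) untouched and gives an ether that tolerates Grignard, hydride and organolithium chemistry.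

Step 5
Reactants: 7 (S)-(3-bromo-2-methylpropoxy)(tert-butyl)dimethylsilane, 8 (E)-N-methoxy-N-methylbut-2-enamide
Product: 10 (2E,6R)-7-(TBS-oxy)-6-methylhept-2-en-4-one, via alkylmagnesium bromide 9 (not isolated)
Conditions: Mg, THF, 40 °C; then 8, THF, −20 to 0 °C; sat. NH4Cl
Reagents that add atoms: none
Why: Grignard formation followed by acyl substitution on the Weinreb amide should stop at the ketone, because the chelated tetrahedral intermediate survives until work-up; the stereocentre is remote from the reacting carbon.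

Step 6
Reactants: 10 (2E,6R)-7-(TBS-oxy)-6-methylhept-2-en-4-one
Product: 11 (2E,4R,6R)-7-(TBS-oxy)-6-methylhept-2-en-4-ol
Conditions: (S)-Me-CBS oxazaborolidine, catecholborane, toluene, −78 °C; MeOH, then aq. NaOH
Reagents that add atoms: none
Why: In the Corey–Bakshi–Shibata reduction the (S)-catalyst should treat the propenyl group as the large substituent and deliver hydride to give the (4R)-carbinol (the future C13), catecholborane at low temperature avoiding alkene hydroboration; the minor 4S epimer is to be removed by chromatography at this stage.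

Step 7
Reactants: 5 2-Ar-acetic acid, 11 (2E,4R,6R)-7-(TBS-oxy)-6-methylhept-2-en-4-ol
Product: 12 (2E,4R,6R)-7-(TBS-oxy)-6-methylhept-2-en-4-yl 2-Ar-acetate
Conditions: DCC, DMAP (cat.), CH2Cl2, 0 °C to rt
Reagents that add atoms: none
Why: Steglich esterification acylates the secondary allylic alcohol on oxygen without allylic transposition, so the carbinol configuration is retained.

Step 8
Reactants: 12 (2E,4R,6R)-7-(TBS-oxy)-6-methylhept-2-en-4-yl 2-Ar-acetate
Product: 15 (2S,3S,4E,7R)-2-Ar-8-(TBS-oxy)-3,7-dimethyloct-4-enoic acid, via Z-silyl ketene acetal 13 (not isolated), via trimethylsilyl ester 14 (not isolated)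
Conditions: LiHMDS, THF/DMPU, −78 °C; TMSCl/Et3N, −78 °C to rt; aq. citric acid work-up
Reagents that add atoms: none
Why: In this Ireland–Claisen rearrangement the conjugated arylacetate enolate should form with the aryl group cis to O–Li (reinforced by DMPU); its silyl ketene acetal rearranges through a chair with the aryl group, the crotyl methyl and the carbinol substituent all equatorial, so the (R)-carbinol is transferred into the syn (4S,11S) pair and an E alkene.

Step 9
Reactants: 15 (2S,3S,4E,7R)-2-Ar-8-(TBS-oxy)-3,7-dimethyloct-4-enoic acid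
Product: 16 (2S,3S,4E,7R)-2-Ar-8-(TBS-oxy)-3,7-dimethyloct-4-en-1-ol
Conditions: LiAlH4, THF, 0 °C to rt; Fieser work-up
Reagents that add atoms: none
Why: Hydride reduction of the carboxylate to the primary alcohol (the C3 carbinol) should proceed at a temperature at which the aryl bromide, the isolated alkene and the ethers are inert and the carboxylate-bearing C4 does not epimerise.

Step 10
Reactants: 16 (2S,3S,4E,7R)-2-Ar-8-(TBS-oxy)-3,7-dimethyloct-4-en-1-ol
Product: 17 (2S,3S,7R)-2-Ar-8-(TBS-oxy)-3,7-dimethyloctan-1-ol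
Conditions: 2-nitrobenzenesulfonohydrazide (excess, in portions), Et3N, CH2Cl2, rt
Reagents that add atoms: none
Why: Diimide reduction transfers H2 to the C12=C13 alkene in a concerted, metal-free way, so neither C–Br hydrogenolysis nor double-bond migration towards the allylic C11 stereocentre can occur.

Step 11
Reactants: 17 (2S,3S,7R)-2-Ar-8-(TBS-oxy)-3,7-dimethyloctan-1-ol
Product: 18 (2S,3S,7R)-2-Ar-8-(TBS-oxy)-3,7-dimethyloctyl 4-methylbenzenesulfonate
Conditions: TsCl, Et3N, DMAP (cat.), CH2Cl2, 0 °C to rt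
Reagents that add atoms: 4-methylbenzenesulfonyl chloride, Cc1ccc(cc1)S(Cl)(=O)=O
Why: Sulfonylation of the primary alcohol activates C3 without involving the adjacent C4 stereocentre.

Step 12
Reactants: 18 (2S,3S,7R)-2-Ar-8-(TBS-oxy)-3,7-dimethyloctyl 4-methylbenzenesulfonate
Product: 19 tert-butyl{[(2R,6S,7S)-7-Ar-2,6-dimethylundec-10-en-1-yl]oxy}dimethylsilane
Conditions: allylMgBr, CuI (10 mol %), THF, −40 to 0 °C
Reagents that add atoms: allylmagnesium bromide, C=CC[Mg]Br
Why: Copper-catalysed sp3–sp3 coupling of the allyl Grignard reagent with the primary tosylate (SN2 at C3) should be faster than any reaction at the aryl bromide at this temperature and adds C2, C1 and C20 in one step.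

Step 13
Reactants: 19 tert-butyl{[(2R,6S,7S)-7-Ar-2,6-dimethylundec-10-en-1-yl]oxy}dimethylsilane
Product: 20 tert-butyl{[(2R,6S,7S)-7-Ar-2,6-dimethyl-9-(oxiran-2-yl)nonyl]oxy}dimethylsilane (both epimers at the oxirane carbon)
Conditions: mCPBA, NaHCO3, CH2Cl2, 0 °C to rt
Reagents that add atoms: 3-chloroperbenzoic acid, OOC(=O)c1cccc(Cl)c1
Why: Prilezhaev epoxidation of the monosubstituted alkene is chemoselective over the brominated arene and the ethers; the remote stereocentres give no facial bias, so both C1 epimers are expected and are sorted out in the next step.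

Step 14
Reactants: 20 tert-butyl{[(2R,6S,7S)-7-Ar-2,6-dimethyl-9-(oxiran-2-yl)nonyl]oxy}dimethylsilane (both epimers)
Product: 21 tert-butyl{[(2R,6S,7S)-7-Ar-2,6-dimethyl-9-[(2R)-oxiran-2-yl]nonyl]oxy}dimethylsilane
Conditions: (R,R)-(salen)Co(III)OAc (1 mol %), H2O (0.55 equiv), THF, 0 °C to rt
Reagents that add atoms: none
Why: In the Jacobsen hydrolytic kinetic resolution the (R,R)-catalyst hydrolyses the (S)-configured monoalkyl oxirane, so the (2R)-oxirane should remain under pure catalyst control and is separated from the polar diol by chromatography.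

Step 15
Reactants: 21 tert-butyl{[(2R,6S,7S)-7-Ar-2,6-dimethyl-9-[(2R)-oxiran-2-yl]nonyl]oxy}dimethylsilane
Product: 23 [(1R,4S)-7,8-bis(methoxymethoxy)-4-[(2S,6R)-7-(TBS-oxy)-6-methylheptan-2-yl]-1,2,3,4-tetrahydronaphthalen-1-yl]methanol, via C8a aryllithium 22 (not isolated)
Conditions: t-BuLi (2.1 equiv), THF, −78 °C; then −78 to 0 °C; sat. NH4Cl
Reagents that add atoms: none
Why: At −78 °C t-BuLi exchanges the C8a bromine (the second equivalent destroys t-BuBr) far faster than it attacks the oxirane or the ethers, and the aryllithium, held by the C8 MOM oxygen, opens the tethered oxirane by intramolecular SN2 as the solution warms. The closest known reaction type is the Parham cyclisation, that is halogen–lithium exchange followed by ring closure of an ω-(o-lithioaryl)alkyl oxirane to a benzo-fused carbinol. The carbocycle C1–C2–C3–C4–C4a–C8a closes in the 6-exo-tet mode. C1 is set by the (R)-oxirane carbon reacting with clean inversion, so the (1R) centre and its trans relationship to the existing C4 centre come from the acyclic precursor and not from ring bias. The step needs exo attack at C1 to win over 7-endo attack at C20; the tether secures this, because backside approach to the internal carbon is collinear with its C–O bond in a chair-like six-membered array, whereas the endo path would place the C20–O bond inside a strained seven-membered array that contains the planar arene. An electrophilic ring closure could not replace it, since the arene would react at C5 (para to O8), whereas the bromine fixes the nucleophilic site at C8a.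

Step 16
Reactants: 23 [(1R,4S)-7,8-bis(methoxymethoxy)-4-[(2S,6R)-7-(TBS-oxy)-6-methylheptan-2-yl]-1,2,3,4-tetrahydronaphthalen-1-yl]methanol
Product: 24 [(1R,4S)-7,8-bis(methoxymethoxy)-4-[(2S,6R)-7-(TBS-oxy)-6-methylheptan-2-yl]-1,2,3,4-tetrahydronaphthalen-1-yl]methyl 4-methylbenzenesulfonate
Conditions: TsCl, Et3N, DMAP (cat.), CH2Cl2, 0 °C to rt
Reagents that add atoms: 4-methylbenzenesulfonyl chloride, Cc1ccc(cc1)S(Cl)(=O)=O
Why: Sulfonylation of the primary C20 alcohol takes place on oxygen only, so the C1 stereocentre is not involved.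

Step 17
Reactants: 24 the C20 tosylate
Product: 25 (1R,4S)-7,8-bis(methoxymethoxy)-1-methyl-4-[(2S,6R)-7-(TBS-oxy)-6-methylheptan-2-yl]-1,2,3,4-tetrahydronaphthalene
Conditions: LiBHEt3, THF, 0 °C to rt
Reagents that add atoms: none
Why: Lithium triethylborohydride displaces the primary tosylate by direct SN2 hydride attack at C20, which turns the hydroxymethyl group into the C1 methyl without touching C1 and outruns any aryl-assisted ionisation.

Step 18
Reactants: 25 (1R,4S)-7,8-bis(methoxymethoxy)-1-methyl-4-[(2S,6R)-7-(TBS-oxy)-6-methylheptan-2-yl]-1,2,3,4-tetrahydronaphthalene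
Product: 27 tert-butyl (5R,8S)-3,4-bis(methoxymethoxy)-5-methyl-8-[(2S,6R)-7-(TBS-oxy)-6-methylheptan-2-yl]-5,6,7,8-tetrahydronaphthalene-2-carboxylate, via C6 aryllithium 26 (not isolated)
Conditions: n-BuLi, TMEDA, THF, −20 to 0 °C; Boc2O, −78 °C to rt; sat. NH4Cl
Reagents that add atoms: di-tert-butyl dicarbonate, CC(C)(C)OC(=O)OC(=O)OC(C)(C)C
Why: In this directed ortho-metalation the C7 MOM ether guides the base to C6, the only ring position ortho to an oxygen, and acylation of the aryllithium with Boc2O should give the tert-butyl ester directly.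

Step 19
Reactants: 27 the silyl ether tert-butyl ester
Product: 28 tert-butyl (5R,8S)-8-[(2S,6R)-7-hydroxy-6-methylheptan-2-yl]-3,4-bis(methoxymethoxy)-5-methyl-5,6,7,8-tetrahydronaphthalene-2-carboxylate
Conditions: TBAF, THF, 0 °C to rt
Reagents that add atoms: none
Why: Fluoride desilylation frees the C16 alcohol while the hindered tert-butyl ester and the MOM acetals are stable to these mildly basic conditions.

Step 20
Reactants: 29 caffeic acid, (E)-3-(3,4-dihydroxyphenyl)prop-2-enoic acid
Product: 31 (E)-3-[3,4-bis(methoxymethoxy)phenyl]prop-2-enoic acid, via tris-MOM caffeate 30 (not isolated)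
Conditions: MOMCl, i-Pr2NEt, CH2Cl2, 0 °C to rt; concentrate; LiOH, THF/MeOH/H2O, rt; then 1 M HCl to pH 4 at 0 °C
Reagents that add atoms: chloromethyl methyl ether, COCCl
Why: Exhaustive O-alkylation followed by saponification works because the MOM ester is an acyl acetal cleaved by hydroxide, whereas the aryl MOM ethers are base-stable.

Step 21
Reactants: 28 the C16 alcohol, 31 (E)-3-[3,4-bis(methoxymethoxy)phenyl]prop-2-enoic acid
Product: 32 tert-butyl (5R,8S)-8-[(2S,6R)-7-{[(2E)-3-[3,4-bis(methoxymethoxy)phenyl]prop-2-enoyl]oxy}-6-methylheptan-2-yl]-3,4-bis(methoxymethoxy)-5-methyl-5,6,7,8-tetrahydronaphthalene-2-carboxylate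
Conditions: DCC, DMAP (cat.), CH2Cl2, 0 °C to rt
Reagents that add atoms: none
Why: Steglich esterification of the unhindered primary alcohol should be clean, since every phenol and the ring carboxyl are masked and the E alkene is not touched.

Step 22
Reactants: 32 the fully protected ester
Product: 33 (5R,8S)-8-[(2S,6R)-7-{[(2E)-3-(3,4-dihydroxyphenyl)prop-2-enoyl]oxy}-6-methylheptan-2-yl]-3,4-dihydroxy-5-methyl-5,6,7,8-tetrahydronaphthalene-2-carboxylic acid (CNP0492979.1)
Conditions: TFA/CH2Cl2/H2O (10:10:1), argon, 0 °C to rt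
Reagents that add atoms: none
Why: Acidolysis should remove the four MOM acetals (oxocarbenium ions trapped by water) and the tert-butyl ester (alkyl–oxygen cleavage to isobutene) in one operation, while the primary cinnamate ester and all four stereocentres are stable to acid at room temperature.

Compound list
1 | 2-bromo-3,4-dihydroxybenzaldehyde | O=Cc1ccc(O)c(O)c1Br | starting material
2 | 2-bromo-3,4-bis(methoxymethoxy)benzaldehyde | O=Cc1ccc(OCOC)c(OCOC)c1Br | intermediate
3 | N-[2-Ar-1-(4-methylbenzenesulfonyl)ethenyl]formamide | O=CNC(=Cc1ccc(OCOC)c(OCOC)c1Br)S(=O)(=O)c1ccc(C)cc1 | intermediate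
4 | 2-[2-bromo-3,4-bis(methoxymethoxy)phenyl]acetonitrile | N#CCc1ccc(OCOC)c(OCOC)c1Br | intermediate
5 | 2-[2-bromo-3,4-bis(methoxymethoxy)phenyl]acetic acid | OC(=O)Cc1ccc(OCOC)c(OCOC)c1Br | intermediate
6 | (S)-3-bromo-2-methylpropan-1-ol | C[C@H](CBr)CO | starting material
7 | (S)-(3-bromo-2-methylpropoxy)(tert-butyl)dimethylsilane | C[C@H](CBr)CO[Si](C)(C)C(C)(C)C | intermediate
8 | (E)-N-methoxy-N-methylbut-2-enamide | C/C=C/C(=O)N(C)OC | starting material
9 | (S)-[3-(tert-butyldimethylsilyloxy)-2-methylpropyl]magnesium bromide | C[C@H](C[Mg]Br)CO[Si](C)(C)C(C)(C)C | intermediate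
10 | (2E,6R)-7-(tert-butyldimethylsilyloxy)-6-methylhept-2-en-4-one | C/C=C/C(=O)C[C@@H](C)CO[Si](C)(C)C(C)(C)C | intermediate
11 | (2E,4R,6R)-7-(tert-butyldimethylsilyloxy)-6-methylhept-2-en-4-ol | C/C=C/[C@H](O)C[C@@H](C)CO[Si](C)(C)C(C)(C)C | intermediate
12 | (2E,4R,6R)-7-(tert-butyldimethylsilyloxy)-6-methylhept-2-en-4-yl 2-[2-bromo-3,4-bis(methoxymethoxy)phenyl]acetate | C/C=C/[C@H](OC(=O)Cc1ccc(OCOC)c(OCOC)c1Br)C[C@@H](C)CO[Si](C)(C)C(C)(C)C | intermediate
13 | (Z)-O-trimethylsilyl ketene acetal of 12 (aryl cis to OSiMe3) | C/C=C/[C@H](O/C(O[Si](C)(C)C)=C/c1ccc(OCOC)c(OCOC)c1Br)C[C@@H](C)CO[Si](C)(C)C(C)(C)C | intermediate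
14 | trimethylsilyl (2S,3S,4E,7R)-2-Ar-8-(tert-butyldimethylsilyloxy)-3,7-dimethyloct-4-enoate | C[C@H](C/C=C/[C@H](C)[C@H](C(=O)O[Si](C)(C)C)c1ccc(OCOC)c(OCOC)c1Br)CO[Si](C)(C)C(C)(C)C | intermediate
15 | (2S,3S,4E,7R)-2-[2-bromo-3,4-bis(methoxymethoxy)phenyl]-8-(tert-butyldimethylsilyloxy)-3,7-dimethyloct-4-enoic acid | C[C@H](C/C=C/[C@H](C)[C@H](C(=O)O)c1ccc(OCOC)c(OCOC)c1Br)CO[Si](C)(C)C(C)(C)C | intermediate
16 | (2S,3S,4E,7R)-2-[2-bromo-3,4-bis(methoxymethoxy)phenyl]-8-(tert-butyldimethylsilyloxy)-3,7-dimethyloct-4-en-1-ol | C[C@H](C/C=C/[C@H](C)[C@H](CO)c1ccc(OCOC)c(OCOC)c1Br)CO[Si](C)(C)C(C)(C)C | intermediate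
17 | (2S,3S,7R)-2-[2-bromo-3,4-bis(methoxymethoxy)phenyl]-8-(tert-butyldimethylsilyloxy)-3,7-dimethyloctan-1-ol | C[C@H](CCC[C@H](C)[C@H](CO)c1ccc(OCOC)c(OCOC)c1Br)CO[Si](C)(C)C(C)(C)C | intermediate
18 | (2S,3S,7R)-2-[2-bromo-3,4-bis(methoxymethoxy)phenyl]-8-(tert-butyldimethylsilyloxy)-3,7-dimethyloctyl 4-methylbenzenesulfonate | C[C@H](CCC[C@H](C)[C@H](COS(=O)(=O)c1ccc(C)cc1)c1ccc(OCOC)c(OCOC)c1Br)CO[Si](C)(C)C(C)(C)C | intermediate
19 | tert-butyl{[(2R,6S,7S)-7-[2-bromo-3,4-bis(methoxymethoxy)phenyl]-2,6-dimethylundec-10-en-1-yl]oxy}dimethylsilane | C[C@H](CCC[C@H](C)[C@H](CCC=C)c1ccc(OCOC)c(OCOC)c1Br)CO[Si](C)(C)C(C)(C)C | intermediate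
20 | tert-butyl{[(2R,6S,7S)-7-[2-bromo-3,4-bis(methoxymethoxy)phenyl]-2,6-dimethyl-9-(oxiran-2-yl)nonyl]oxy}dimethylsilane, both oxirane epimers | C[C@H](CCC[C@H](C)[C@H](CCC1CO1)c2ccc(OCOC)c(OCOC)c2Br)CO[Si](C)(C)C(C)(C)C | intermediate
21 | tert-butyl{[(2R,6S,7S)-7-[2-bromo-3,4-bis(methoxymethoxy)phenyl]-2,6-dimethyl-9-[(2R)-oxiran-2-yl]nonyl]oxy}dimethylsilane | C[C@H](CCC[C@H](C)[C@H](CC[C@@H]1CO1)c2ccc(OCOC)c(OCOC)c2Br)CO[Si](C)(C)C(C)(C)C | intermediate
22 | C8a aryllithium of 21 (lithium in place of bromine) | C[C@H](CCC[C@H](C)[C@H](CC[C@@H]1CO1)c2ccc(OCOC)c(OCOC)c2[Li])CO[Si](C)(C)C(C)(C)C | intermediate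
23 | [(1R,4S)-7,8-bis(methoxymethoxy)-4-[(2S,6R)-7-(tert-butyldimethylsilyloxy)-6-methylheptan-2-yl]-1,2,3,4-tetrahydronaphthalen-1-yl]methanol | C[C@H](CCC[C@H](C)[C@@H]1CC[C@@H](CO)c2c1ccc(OCOC)c2OCOC)CO[Si](C)(C)C(C)(C)C | intermediate
24 | [(1R,4S)-7,8-bis(methoxymethoxy)-4-[(2S,6R)-7-(tert-butyldimethylsilyloxy)-6-methylheptan-2-yl]-1,2,3,4-tetrahydronaphthalen-1-yl]methyl 4-methylbenzenesulfonate | C[C@H](CCC[C@H](C)[C@@H]1CC[C@@H](COS(=O)(=O)c3ccc(C)cc3)c2c1ccc(OCOC)c2OCOC)CO[Si](C)(C)C(C)(C)C | intermediate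
25 | (1R,4S)-7,8-bis(methoxymethoxy)-1-methyl-4-[(2S,6R)-7-(tert-butyldimethylsilyloxy)-6-methylheptan-2-yl]-1,2,3,4-tetrahydronaphthalene | C[C@H](CCC[C@H](C)[C@@H]1CC[C@@H](C)c2c1ccc(OCOC)c2OCOC)CO[Si](C)(C)C(C)(C)C | intermediate
26 | C6 aryllithium of 25 | C[C@H](CCC[C@H](C)[C@@H]1CC[C@@H](C)c2c1cc([Li])c(OCOC)c2OCOC)CO[Si](C)(C)C(C)(C)C | intermediate
27 | tert-butyl (5R,8S)-3,4-bis(methoxymethoxy)-5-methyl-8-[(2S,6R)-7-(tert-butyldimethylsilyloxy)-6-methylheptan-2-yl]-5,6,7,8-tetrahydronaphthalene-2-carboxylate | C[C@H](CCC[C@H](C)[C@@H]1CC[C@@H](C)c2c1cc(C(=O)OC(C)(C)C)c(OCOC)c2OCOC)CO[Si](C)(C)C(C)(C)C | intermediate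
28 | tert-butyl (5R,8S)-8-[(2S,6R)-7-hydroxy-6-methylheptan-2-yl]-3,4-bis(methoxymethoxy)-5-methyl-5,6,7,8-tetrahydronaphthalene-2-carboxylate | C[C@H](CCC[C@H](C)[C@@H]1CC[C@@H](C)c2c1cc(C(=O)OC(C)(C)C)c(OCOC)c2OCOC)CO | intermediate
29 | caffeic acid | OC(=O)/C=C/c1ccc(O)c(O)c1 | starting material
30 | methoxymethyl (E)-3-[3,4-bis(methoxymethoxy)phenyl]prop-2-enoate | COCOC(=O)/C=C/c1ccc(OCOC)c(OCOC)c1 | intermediate
31 | (E)-3-[3,4-bis(methoxymethoxy)phenyl]prop-2-enoic acid | OC(=O)/C=C/c1ccc(OCOC)c(OCOC)c1 | intermediate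
32 | tert-butyl (5R,8S)-8-[(2S,6R)-7-{[(2E)-3-[3,4-bis(methoxymethoxy)phenyl]prop-2-enoyl]oxy}-6-methylheptan-2-yl]-3,4-bis(methoxymethoxy)-5-methyl-5,6,7,8-tetrahydronaphthalene-2-carboxylate | C[C@H](CCC[C@H](C)[C@@H]1CC[C@@H](C)c2c1cc(C(=O)OC(C)(C)C)c(OCOC)c2OCOC)COC(=O)/C=C/c1ccc(OCOC)c(OCOC)c1 | intermediate
33 | (5R,8S)-8-[(2S,6R)-7-{[(2E)-3-(3,4-dihydroxyphenyl)prop-2-enoyl]oxy}-6-methylheptan-2-yl]-3,4-dihydroxy-5-methyl-5,6,7,8-tetrahydronaphthalene-2-carboxylic acid (CNP0492979.1) | C[C@H](CCC[C@H](C)[C@@H]1CC[C@@H](C)c2c1cc(C(=O)O)c(O)c2O)COC(=O)/C=C/c1ccc(O)c(O)c1 | target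

Total step count: 22.
Longest linear sequence: 18 steps (steps 1–3, 7–19, 21, 22 from compound 1; the branch from compound 6 through steps 4–6 is equally long).

Steps most likely to fail

1. Step 15 (ring closure). The aryllithium may be protonated before it cyclises, or the opening may leak into the seven-membered (endo) mode. The fallback forms the same C1–C8a bond by palladium enolate arylation and sets C1 by equilibration instead of by inversion. It sets out from alkene 19. Hydroboration–oxidation (9-BBN, THF; NaOH/H2O2) should give (5S,6S,10R)-5-Ar-11-(TBS-oxy)-6,10-dimethylundecan-1-ol F1. Oxidation with TEMPO/PhI(OAc)2 in MeCN/H2O should give the corresponding undecanoic acid F2, and MeI/K2CO3 in DMF its methyl ester F3. Intramolecular α-arylation of the ester enolate (Pd2(dba)3, P(t-Bu)3, LiHMDS, toluene) should then close the ring to the methyl tetralin-1-carboxylate F4. C1 of F4 is epimerisable, and NaOMe/MeOH should drive it to the 1,4-trans isomer, in which both the C1 ester (peri to the C8 MOM ether) and the C4 chain (peri to C5–H) can sit pseudoaxial. Reduction with LiAlH4 returns to the route at alcohol 23.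

2. Step 22 (global deprotection). Formaldehyde equivalents and tert-butyl cations released by the acid may alkylate the freed catechol rings, or the caffeate ester may be cleaved. The fallback unmasks the two catechols in two separate operations and sets out from alcohol 28 and caffeic acid 29. Silylation of 29 (TBSCl, imidazole, DMF) should give the tris-silyl compound tert-butyldimethylsilyl (E)-3-[3,4-bis(TBS-oxy)phenyl]prop-2-enoate F5. Cleavage of the silyl ester (K2CO3, THF/H2O) should give (E)-3-[3,4-bis(TBS-oxy)phenyl]prop-2-enoic acid F6. DCC/DMAP coupling with 28 should give the bis-silyl caffeate ester F7. TFA/CH2Cl2/H2O should then remove only the two ring MOM groups and the tert-butyl ester, the more reactive caffeoyl ring staying masked, to give the bis-silyl carboxylic acid F8. Near-neutral fluoride (KHF2, MeOH, rt) removes the two aryl silyl ethers and arrives at target 33.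

3. Step 6 (carbinol configuration). Facial discrimination in the hydride transfer may be insufficient, because the propenyl and the β-branched alkyl group differ only moderately in size, and the resulting epimer would later become a remote diastereomer that is hard to remove. The fallback replaces the enone reduction by an ynone reduction with a wider steric and electronic gap and sets out from bromide 7, used as Grignard reagent 9. Acylation with N-methoxy-N-methylbut-2-ynamide should give (6R)-7-(TBS-oxy)-6-methylhept-2-yn-4-one F9. Noyori transfer hydrogenation (RuCl[(R,R)-TsDPEN](p-cymene), i-PrOH) should give (4R,6R)-7-(TBS-oxy)-6-methylhept-2-yn-4-ol F10. trans-Selective hydroalumination of the propargylic alcohol with Red-Al (THF, 0 °C) returns to the route at allylic alcohol 11.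

Further compounds
F1 | step 15 | (5S,6S,10R)-5-[2-bromo-3,4-bis(methoxymethoxy)phenyl]-11-(tert-butyldimethylsilyloxy)-6,10-dimethylundecan-1-ol | C[C@H](CCC[C@H](C)[C@H](CCCCO)c1ccc(OCOC)c(OCOC)c1Br)CO[Si](C)(C)C(C)(C)C
F2 | step 15 | (5S,6S,10R)-5-[2-bromo-3,4-bis(methoxymethoxy)phenyl]-11-(tert-butyldimethylsilyloxy)-6,10-dimethylundecanoic acid | C[C@H](CCC[C@H](C)[C@H](CCCC(=O)O)c1ccc(OCOC)c(OCOC)c1Br)CO[Si](C)(C)C(C)(C)C
F3 | step 15 | methyl (5S,6S,10R)-5-[2-bromo-3,4-bis(methoxymethoxy)phenyl]-11-(tert-butyldimethylsilyloxy)-6,10-dimethylundecanoate | C[C@H](CCC[C@H](C)[C@H](CCCC(=O)OC)c1ccc(OCOC)c(OCOC)c1Br)CO[Si](C)(C)C(C)(C)C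
F4 | step 15 | methyl (1R,4S)-7,8-bis(methoxymethoxy)-4-[(2S,6R)-7-(tert-butyldimethylsilyloxy)-6-methylheptan-2-yl]-1,2,3,4-tetrahydronaphthalene-1-carboxylate | C[C@H](CCC[C@H](C)[C@@H]1CC[C@@H](C(=O)OC)c2c1ccc(OCOC)c2OCOC)CO[Si](C)(C)C(C)(C)C
F5 | step 22 | tert-butyldimethylsilyl (E)-3-[3,4-bis(tert-butyldimethylsilyloxy)phenyl]prop-2-enoate | CC(C)(C)[Si](C)(C)OC(=O)/C=C/c1ccc(O[Si](C)(C)C(C)(C)C)c(O[Si](C)(C)C(C)(C)C)c1
F6 | step 22 | (E)-3-[3,4-bis(tert-butyldimethylsilyloxy)phenyl]prop-2-enoic acid | OC(=O)/C=C/c1ccc(O[Si](C)(C)C(C)(C)C)c(O[Si](C)(C)C(C)(C)C)c1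
F7 | step 22 | tert-butyl (5R,8S)-8-[(2S,6R)-7-{[(2E)-3-[3,4-bis(tert-butyldimethylsilyloxy)phenyl]prop-2-enoyl]oxy}-6-methylheptan-2-yl]-3,4-bis(methoxymethoxy)-5-methyl-5,6,7,8-tetrahydronaphthalene-2-carboxylate | C[C@H](CCC[C@H](C)[C@@H]1CC[C@@H](C)c2c1cc(C(=O)OC(C)(C)C)c(OCOC)c2OCOC)COC(=O)/C=C/c1ccc(O[Si](C)(C)C(C)(C)C)c(O[Si](C)(C)C(C)(C)C)c1
F8 | step 22 | (5R,8S)-8-[(2S,6R)-7-{[(2E)-3-[3,4-bis(tert-butyldimethylsilyloxy)phenyl]prop-2-enoyl]oxy}-6-methylheptan-2-yl]-3,4-dihydroxy-5-methyl-5,6,7,8-tetrahydronaphthalene-2-carboxylic acid | C[C@H](CCC[C@H](C)[C@@H]1CC[C@@H](C)c2c1cc(C(=O)O)c(O)c2O)COC(=O)/C=C/c1ccc(O[Si](C)(C)C(C)(C)C)c(O[Si](C)(C)C(C)(C)C)c1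
F9 | step 6 | (6R)-7-(tert-butyldimethylsilyloxy)-6-methylhept-2-yn-4-one | CC#CC(=O)C[C@@H](C)CO[Si](C)(C)C(C)(C)C
F10 | step 6 | (4R,6R)-7-(tert-butyldimethylsilyloxy)-6-methylhept-2-yn-4-ol | CC#C[C@H](O)C[C@@H](C)CO[Si](C)(C)C(C)(C)C
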